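## Structural features

The target is a flavone: benzo ring A is fused through C4a–C8a to the 4-pyranone ring C, which carries a methoxy group at C3 and ring B at C2 through the C2–C1′ bond. There is no stereocentre and no axis that needs control, so the whole problem is one of substitution pattern. Ring A has no C–H at all: C5, C6, C7 and C8 carry OH, OMe, OH and OMe in strict alternation, C8a carries the ring oxygen and C4a the C4 carbonyl. Ring B is a 1,2,4,5-tetrasubstituted benzene with OMe at C2′ and C5′ and a free OH at C4′, para to the C2–C1′ bond. The fragile points are the electron-rich polyphenol rings, which oxidise to quinones in air under base, and the need to keep three phenols (O5, O7, O4′) distinct from five methyl ethers. The real difficulty is ring A: five contiguous oxygenated carbons of three kinds on a hexasubstituted ring, which a route from a bought arene can only reach by a long protecting-group sequence. The key step exploits the local mirror plane of ring A through C4a and C7. C6–C7–C8 with their oxygens is the skeleton of 1,3-dimethoxyacetone (a ketone carbon between two CH–OMe carbons) and C5–C4a–C8a is a malonyl unit. Ring A without ring C is therefore the C2v-symmetric 2,4-dimethoxyphloroglucinol, whose two ortho hydroxyls (the future O5 and O1) are equivalent.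

## Logic of the disconnections

12 to 11. The O4′–benzyl bond is cut (a benzyl ether is placed on O4′). O4′ is the only phenol that has to be masked, because ring B passes through an acylation, a Claisen carboxylation and a thermal condensation; O5 and O7 are never protected. Nothing is gained in skeleton, but the endgame becomes free of phenol interference on ring B. The forward step must remove the benzyl group without reducing the C2=C3 bond of ring C.

11 to 5 and 9 (through 10). The C4–C4a and O1–C2 bonds are cut, which opens ring C. In 5 the only ring C–H is C4a and it lies between two equivalent hydroxyls, so an acyl carbon can enter only there and either hydroxyl closes to the same flavone. The flavone falls to a symmetric arene and an acyclic β-keto ester that already holds ring B, C2, C3 with its methoxy group and C4. The forward step must acylate C4a with the ester carbon (chromone sense) and not attack the ketone with the ring carbon (coumarin sense).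

5 to 2 and 3 (through 4). This is the key disconnection: the C5–C6 and C8–C8a bonds of ring A are cut. The mirror plane through C4a and C7 divides the ring into a ketone flanked by two methoxy-bearing carbons (C6–C7–C8) and a 1,3-diacyl unit (C5–C4a–C8a). A hexasubstituted arene with five differentiated oxygens falls to two symmetric three-carbon chains. O7 comes from the ketone as a free phenol, O6 and O8 come as methyl ethers, and O5 and O8a come from the acyl carbons, so ring A needs no protecting group. The forward step must make both new bonds at carbon, the second one intramolecularly, and must suppress acylation at the ketone oxygen.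

2 to 1. The O–Si bond is cut. The ketone has to react as a carbon nucleophile at both α-carbons in turn while its oxygen stays masked. Because 1 is symmetric, only one enol ether can form.

9 to 8. The C3–C4 bond (flavone numbering) between the methoxy-bearing carbon and the ester carbon is cut. The methoxymethylene group is the only enolisable position of 8, so a one-carbon carbonate electrophile can enter only there. The forward step needs excess base to hold the product as its enolate.

8 to 7. The C2–C1′ bond (flavone numbering), the aryl–acyl bond, is cut. C1′ is para to O4′ and ortho to the 2′-methoxy group, the only position of ring B with a para oxygen donor, so an unfunctionalised arene can be acylated there. The ketone falls to an arene and a two-carbon methoxyacetyl donor. The forward step must spare the benzyl ether and the methoxy group ortho to the new ketone.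

7 to 6. The O–benzyl bond is cut; the forward step is alkylation of the single phenol.

## Other disconnections considered

Alternative 1: the route most chemists would draw first cuts C2–C3 and O1–C2 of ring C. A fully substituted acetophenone, 1-[4,6-bis(benzyloxy)-2-hydroxy-3,5-dimethoxyphenyl]-2-methoxyethan-1-one A1, would be O-aroylated with a ring B acid chloride. The forward key step is a Baker–Venkataraman aroyl shift followed by acid cyclodehydration (or the Allan–Robinson variant). The chosen plan is preferred because this key step builds only ring C. Ring A of A1 would have to be bought as an arene, and its five oxygens sorted by a sequence of selective alkylations and dealkylations, which is where the step count and the regiochemical risk of this target sit.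

Alternative 2: cut C2–C1′ between rings C and B. The chromone 5,7-bis(benzyloxy)-3,6,8-trimethoxy-4H-chromen-4-one A2 has C2–H as its only ring C–H. It would be zincated there with (TMP)2Zn·2MgCl2·2LiCl and joined to 1-(benzyloxy)-4-iodo-2,5-dimethoxybenzene A3 by a Pd(PPh3)4-catalysed Negishi coupling. The selectivity is sound, but the step solves the easiest bond of the target. A2 needs the same fully substituted ring A acetophenone as alternative 1 plus a one-carbon annulation, so the route is longer and ring A stays unsolved.

Alternative 3: cut C8–C8a and C4a–C5 so that C5–C8 come from a squaric ester. The pyranone 2-[4-(benzyloxy)-2,5-dimethoxyphenyl]-3-methoxy-4H-pyran-4-one A4, metalated at C6, would add to 3-methoxy-4-(propan-2-yloxy)cyclobut-3-ene-1,2-dione A5. This would give racemic 4-hydroxy-4-{6-[4-(benzyloxy)-2,5-dimethoxyphenyl]-5-methoxy-4-oxo-4H-pyran-2-yl}-2-methoxy-3-(propan-2-yloxy)cyclobut-2-en-1-one A6. After O-methylation, a Moore-type thermal 4π opening and 6π closure would give the flavone with a free 5-OH directly. This builds ring A onto ring C in one operation, but the two carbonyl groups of A5 differ only by methyl against isopropyl on the remote oxygen. Nothing in the mechanism therefore directs the nucleophile to the carbonyl that places the isopropyl ether at C7 and not at C6. A4 also needs several steps and a site-selective metalation. The chosen [3+3] plan takes the O7 against O6/O8 distinction from the building blocks and is shorter.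

Key step: step 2

Remark: 1, 3 and 6 are taken as catalogue chemicals. 2 is drawn as the Z enol ether; its geometry and the labile CH(OMe) centres of 4, 9 and 10 (all racemic) are erased before the target is reached.

## Steps

Step 1
Reactants: 1 1,3-dimethoxypropan-2-one
Product: 2 (Z)-tert-butyl[(1,3-dimethoxyprop-1-en-2-yl)oxy]dimethylsilane
Conditions: TBSOTf, Et3N, CH2Cl2, 0 °C
Reagents that add atoms: tert-butyldimethylsilyl trifluoromethanesulfonate, CC(C)(C)[Si](C)(C)OS(=O)(=O)C(F)(F)F
Why: Soft enolisation and O-silylation of a ketone (silyl enol ether formation); 1 is symmetric, so only one constitutional isomer can form, and the enol ether geometry is of no consequence.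

Step 2
Reactants: 2 (Z)-tert-butyl[(1,3-dimethoxyprop-1-en-2-yl)oxy]dimethylsilane; 3 malonyl dichloride
Product: 5 2,4-dimethoxybenzene-1,3,5-triol, via acyl chloride 4 (not isolated)
Conditions: slow addition of 3 to 2 (slight excess), Et2O, −20 °C to rt, Ar; then 1 M HCl, THF, rt, Ar
Reagents that add atoms: none
Why: Effenberger cyclization carried through to the aromatic stage: the electron-rich enol ether carbon of 2 is C-acylated by one acyl chloride of 3 and, after loss of a proton from the far methoxymethyl group, the silyl enol ether is re-formed on the other side of the ketone to give 4. The second acyl chloride (or the chlorocarbonyl ketene derived from it) is then attacked by this carbon in a 6-(enolendo)-exo-trig C-acylation that closes ring A, forming the C5–C6 and C8–C8a bonds (flavone numbering) and leaving C4a as the only ring CH. Loss of the silyl group as the silyl chloride and threefold enolisation of the resulting 4,6-dimethoxycyclohexane-1,3,5-trione give the arene, and this aromatisation makes the C-acylation path irreversible. The closest known reaction type is the α,α′-annulation of cyclic ketone enol ethers and silyl enol ethers with malonyl dichloride to bicyclo[3.3.1]nonane-2,4,9-triones; with an open-chain ketone no bridgehead blocks enolisation, so the trione should tautomerise to the phloroglucinol. No stereocentre survives, since the two CH(OMe) centres of the trione are erased by enolisation. The step needs C- over O-acylation in the ring closure (O-attack would give a 4-hydroxy-2-pyranone) and one-to-one stoichiometry: the bulky TBS group keeps the ketone oxygen masked until both C–C bonds are made, slow addition of 3 limits double intermolecular acylation, and the symmetry of 1 removes any regiochemical question. The ketone oxygen becomes O7 as a free phenol while O6 and O8 arrive as methyl ethers, so the OH/OMe alternation is written into the building blocks.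

Step 3
Reactants: 6 2,5-dimethoxyphenol
Product: 7 1-(benzyloxy)-2,5-dimethoxybenzene
Conditions: BnBr, K2CO3, DMF, 50 °C
Reagents that add atoms: benzyl bromide, BrCc1ccccc1
Why: Williamson ether synthesis on the only phenol of 6; the benzyl group masks O4′ through the acylation, Claisen and thermal steps and can be removed at the end without touching the methyl ethers.

Step 4
Reactants: 7 1-(benzyloxy)-2,5-dimethoxybenzene
Product: 8 1-[4-(benzyloxy)-2,5-dimethoxyphenyl]-2-methoxyethan-1-one
Conditions: MeOCH2CO2H, (CF3CO)2O, 85% H3PO4 (cat.), CH2Cl2, 0 °C to rt
Reagents that add atoms: methoxyacetic acid, COCC(=O)O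
Why: Friedel–Crafts acylation by the mixed methoxyacetic trifluoroacetic anhydride formed in the flask, without a metal Lewis acid that could cleave the benzyl ether or the ortho methyl ether. The acyl group should enter para to the benzyloxy group and ortho to one methoxy group, the only position with a para oxygen donor and one free flank (the 1,2,4-trialkoxybenzene pattern); this carbon is the future C1′.

Step 5
Reactants: 8 1-[4-(benzyloxy)-2,5-dimethoxyphenyl]-2-methoxyethan-1-one
Product: 9 methyl 3-[4-(benzyloxy)-2,5-dimethoxyphenyl]-2-methoxy-3-oxopropanoate (racemic)
Conditions: NaH, (MeO)2CO, THF, reflux; then 1 M HCl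
Reagents that add atoms: dimethyl carbonate, COC(=O)OC
Why: Claisen-type C-carboxylation of the ketone enolate with a dialkyl carbonate; the methoxymethylene group is the only enolisable position, and excess base holds 9 as its stabilised enolate, which drives the equilibrium.

Step 6
Reactants: 5 2,4-dimethoxybenzene-1,3,5-triol; 9 methyl 3-[4-(benzyloxy)-2,5-dimethoxyphenyl]-2-methoxy-3-oxopropanoate
Product: 11 2-[4-(benzyloxy)-2,5-dimethoxyphenyl]-5,7-dihydroxy-3,6,8-trimethoxy-4H-chromen-4-one, via 1,3-diketone 10 (not isolated)
Conditions: neat melt, 9 in excess, 240 °C, Ar stream (MeOH and H2O distilled off)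
Reagents that add atoms: none
Why: Mentzer pyrone synthesis: thermal loss of methanol from 9 gives the α-methoxy aroylketene, which acylates C4a of 5, the only ring C–H, directly or through the aryl ester, to give 10; an ortho hydroxyl then adds to the aryl ketone and water is lost to close ring C. Both ortho hydroxyls of 5 are equivalent, so only one flavone can arise, and the uncatalysed thermal mode favours the chromone over the coumarin sense of closure.

Step 7
Reactants: 11 2-[4-(benzyloxy)-2,5-dimethoxyphenyl]-5,7-dihydroxy-3,6,8-trimethoxy-4H-chromen-4-one
Product: 12 5,7,4′-trihydroxy-3,6,8,2′,5′-pentamethoxyflavone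
Conditions: H2 (1 atm), 10% Pd/C, EtOAc–MeOH, rt
Reagents that add atoms: none
Why: Hydrogenolysis of the benzyl aryl ether; the methyl ethers are untouched, and the fully substituted, electron-rich C2=C3 bond of ring C should not be reduced at one atmosphere and room temperature if the reaction is stopped after one equivalent of hydrogen.

## Compound list

1 | 1,3-dimethoxypropan-2-one | COCC(=O)COC | starting material
2 | (Z)-tert-butyl[(1,3-dimethoxyprop-1-en-2-yl)oxy]dimethylsilane | CO/C=C(/COC)O[Si](C)(C)C(C)(C)C | intermediate
3 | malonyl dichloride (propanedioyl dichloride) | O=C(Cl)CC(=O)Cl | starting material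
4 | (Z)-5-[(tert-butyldimethylsilyl)oxy]-4,6-dimethoxy-3-oxohex-5-enoyl chloride (racemic) | CO/C=C(\O[Si](C)(C)C(C)(C)C)C(OC)C(=O)CC(=O)Cl | intermediate
5 | 2,4-dimethoxybenzene-1,3,5-triol | COc1c(O)cc(O)c(OC)c1O | intermediate
6 | 2,5-dimethoxyphenol | COc1ccc(OC)c(O)c1 | starting material
7 | 1-(benzyloxy)-2,5-dimethoxybenzene | COc1ccc(OC)c(OCc2ccccc2)c1 | intermediate
8 | 1-[4-(benzyloxy)-2,5-dimethoxyphenyl]-2-methoxyethan-1-one | COCC(=O)c1cc(OC)c(OCc2ccccc2)cc1OC | intermediate
9 | methyl 3-[4-(benzyloxy)-2,5-dimethoxyphenyl]-2-methoxy-3-oxopropanoate (racemic) | COC(=O)C(OC)C(=O)c1cc(OC)c(OCc2ccccc2)cc1OC | intermediate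
10 | 1-[4-(benzyloxy)-2,5-dimethoxyphenyl]-2-methoxy-3-(2,4,6-trihydroxy-3,5-dimethoxyphenyl)propane-1,3-dione (racemic) | COc1cc(C(=O)C(OC)C(=O)c2c(O)c(OC)c(O)c(OC)c2O)c(OC)cc1OCc1ccccc1 | intermediate
11 | 2-[4-(benzyloxy)-2,5-dimethoxyphenyl]-5,7-dihydroxy-3,6,8-trimethoxy-4H-chromen-4-one | COc1cc(-c2oc3c(OC)c(O)c(OC)c(O)c3c(=O)c2OC)c(OC)cc1OCc1ccccc1 | intermediate
12 | 5,7,4′-trihydroxy-3,6,8,2′,5′-pentamethoxyflavone | COc1cc(-c2oc3c(OC)c(O)c(OC)c(O)c3c(=O)c2OC)c(OC)cc1O | target

## Step count and least certain steps

Total step count: 7. Longest linear sequence: 5 steps (steps 3, 4, 5, 6 and 7).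

Step 2 (key step). The most likely failure is lactonisation: after the first C-acylation the ketone oxygen can lose its silyl group and attack the remaining acyl chloride, giving a 4-hydroxy-2-pyranone in place of the second C–C bond. An open chain has more freedom to reach this geometry than the cyclic substrates of the parent reaction. The HCl released can also protodesilylate 2 before it reacts, and the very electron-rich product can be acylated again by 3. The fallback changes the approach: ring A is taken from a bought arene and its two methoxy groups are introduced late. It sets out from 9 and returns to the route at 11. Thermal Mentzer condensation of 9 with commercial benzene-1,3,5-triol, as in step 6, should give 2-[4-(benzyloxy)-2,5-dimethoxyphenyl]-5,7-dihydroxy-3-methoxy-4H-chromen-4-one F1. Two equivalents of N-bromosuccinimide (THF, 0 °C) should brominate C6 and C8, the two positions flanked by free hydroxyls or the ring oxygen, to give 2-[4-(benzyloxy)-2,5-dimethoxyphenyl]-6,8-dibromo-5,7-dihydroxy-3-methoxy-4H-chromen-4-one F2. Copper-mediated methanolysis (CuBr, NaOMe, DMF–MeOH, 110 °C) should then replace both bromides by methoxide and give 11.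

Step 6. The condensation runs at 240 °C with a benzyl ether, an α-methoxy β-keto ester and a pentaoxygenated phenol. Benzyl transfer or thermal degradation, slow ketene formation from the α-substituted ester, hydrolysis and decarboxylation of 9 by the water released, and closure in the coumarin sense are all conceivable. The fallback replaces the one-pot thermal union by a stepwise, low-temperature sequence. It sets out from 5 and 7 and returns to the route at 10, which is then closed to 11.
- Hoesch reaction of 5 with methoxyacetonitrile (ZnCl2, HCl gas, Et2O, 0 °C; then H2O, reflux) should acylate C4a and give 2-methoxy-1-(2,4,6-trihydroxy-3,5-dimethoxyphenyl)ethan-1-one F3.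
- In parallel, Vilsmeier formylation of 7 (POCl3, DMF) should give 4-(benzyloxy)-2,5-dimethoxybenzaldehyde F4.
- Pinnick oxidation (NaClO2, NaH2PO4, 2-methyl-2-butene) should give 4-(benzyloxy)-2,5-dimethoxybenzoic acid F5.
- Oxalyl chloride with catalytic DMF should give 4-(benzyloxy)-2,5-dimethoxybenzoyl chloride F6.
- The polyanion of F3 (excess LiN(SiMe3)2, THF, −78 °C) should be C-aroylated by F6 to give 10.
- Catalytic TsOH in toluene at 80 °C should cyclodehydrate 10 to 11.

Step 4. The site of acylation is well defined by the substitution pattern. What may go wrong is acid-mediated loss of the benzyl group in the trifluoroacetic medium, or competing trifluoroacetylation of the very activated ring. The fallback replaces electrophilic acylation by an organolithium route. It sets out from 7 and returns to the route at 8. Bromination with N-bromosuccinimide (MeCN, 0 °C) should occur para to the benzyloxy group and give 1-(benzyloxy)-4-bromo-2,5-dimethoxybenzene F7. Bromine–lithium exchange (n-BuLi, THF, −78 °C) and addition of N,2-dimethoxy-N-methylacetamide should give 8.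

## Further compounds

F1 | step 2 | 2-[4-(benzyloxy)-2,5-dimethoxyphenyl]-5,7-dihydroxy-3-methoxy-4H-chromen-4-one | COc1cc(-c2oc3cc(O)cc(O)c3c(=O)c2OC)c(OC)cc1OCc1ccccc1
F2 | step 2 | 2-[4-(benzyloxy)-2,5-dimethoxyphenyl]-6,8-dibromo-5,7-dihydroxy-3-methoxy-4H-chromen-4-one | COc1cc(-c2oc3c(Br)c(O)c(Br)c(O)c3c(=O)c2OC)c(OC)cc1OCc1ccccc1
F3 | step 6 | 2-methoxy-1-(2,4,6-trihydroxy-3,5-dimethoxyphenyl)ethan-1-one | COCC(=O)c1c(O)c(OC)c(O)c(OC)c1O
F4 | step 6 | 4-(benzyloxy)-2,5-dimethoxybenzaldehyde | COc1cc(C=O)c(OC)cc1OCc1ccccc1
F5 | step 6 | 4-(benzyloxy)-2,5-dimethoxybenzoic acid | COc1cc(C(=O)O)c(OC)cc1OCc1ccccc1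
F6 | step 6 | 4-(benzyloxy)-2,5-dimethoxybenzoyl chloride | COc1cc(C(=O)Cl)c(OC)cc1OCc1ccccc1
F7 | step 4 | 1-(benzyloxy)-4-bromo-2,5-dimethoxybenzene | COc1cc(OCc2ccccc2)c(OC)cc1Br
A1 | alternative 1 | 1-[4,6-bis(benzyloxy)-2-hydroxy-3,5-dimethoxyphenyl]-2-methoxyethan-1-one | COCC(=O)c1c(O)c(OC)c(OCc2ccccc2)c(OC)c1OCc1ccccc1
A2 | alternative 2 | 5,7-bis(benzyloxy)-3,6,8-trimethoxy-4H-chromen-4-one | COc1coc2c(OC)c(OCc3ccccc3)c(OC)c(OCc3ccccc3)c2c1=O
A3 | alternative 2 | 1-(benzyloxy)-4-iodo-2,5-dimethoxybenzene | COc1cc(OCc2ccccc2)c(OC)cc1I
A4 | alternative 3 | 2-[4-(benzyloxy)-2,5-dimethoxyphenyl]-3-methoxy-4H-pyran-4-one | COc1c(-c2cc(OC)c(OCc3ccccc3)cc2OC)occc1=O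
A5 | alternative 3 | 3-methoxy-4-(propan-2-yloxy)cyclobut-3-ene-1,2-dione | COC1=C(OC(C)C)C(=O)C1=O
A6 | alternative 3 | 4-hydroxy-4-{6-[4-(benzyloxy)-2,5-dimethoxyphenyl]-5-methoxy-4-oxo-4H-pyran-2-yl}-2-methoxy-3-(propan-2-yloxy)cyclobut-2-en-1-one (racemic) | COC1=C(OC(C)C)C(O)(c2cc(=O)c(OC)c(-c3cc(OC)c(OCc4ccccc4)cc3OC)o2)C1=O
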